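**Locants.** Drimane numbering is used for the decalin: ring A = C1–C5, C10; ring B = C5–C10; C11 = the OCH2 carbon on C9; C12 = the exocyclic CH2 on C8. In these locants the target is 3R,4R,5S,9R,10R.

## The problem

1. The target is an ent-drimane (the mirror-image series of the drimenol/sclareolide chiral pool) carrying umbelliferone as the C11 ether. It is a trans-decalin with five contiguous stereocentres (C3, C4, C5, C10, C9), two of them quaternary (C4, C10).
2. The C4 hydroxymethyl is axial: 1,3-diaxial to the C10 methyl and cis to the equatorial C3 hydroxyl. Neither oxidation of the E-methyl of a polyene terminus nor hydroxymethylation of a 4-methyl enolate gives this arrangement.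
3. C9 carries the aryloxymethyl group equatorially, next to the exocyclic C8=C12 methylene. This centre cannot be corrected later without pulling the double bond into the ring or into conjugation, so it has to be set kinetically.
4. The axial C10 methyl can control everything else: trans protonation at C5, the face of attack at C4 and at C9, and (through the axial C4 substituent) the hydride face at C3. Only C10 has to be set absolutely.
5. The coumarin lactone does not survive hydride, dissolving metal or strong base, and the exocyclic alkene and homoallylic aryl ether do not tolerate strong acid. The coumarin must therefore arrive last.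
6. The feature that makes the key step possible is in ring A: the C3 oxygen is para to the methyl-bearing C10, C5 (ortho to C10) carries the C6–C7 chain, and C4 (ortho to the oxygen) carries a carbon substituent. Ring A is thus the reduced form of a 2-alkyl-3-methyl-6-hydroxybenzoate whose para carbon is C10.
7. In ring B, C11 on C9 and C12 on C8 are the carbonyl carbon and the OCH2 carbon of a butenolide whose α-carbon is C9. The C9–C10 bond can therefore be made by joining an alkenyl carbon to the para carbon of a phenol with loss of aromaticity.

## Retrosynthesis

**C11–O bond.** The aryl ether is cut last, giving triol 15 and umbelliferone 16. Any earlier placement would expose the coumarin to the reductions that build the decalin. The forward reaction must etherify one of three hydroxyls; in 15 only C11–OH is an unhindered primary alcohol (the C4 CH2OH is neopentyl and axial, C3–OH is secondary and flanked by C4).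

**Oxidation levels at C3, C4 and C11; the C4–CH3 bond.** Triol 15 comes from keto diester 14 by one hydride reduction, and 14 from β-keto ester acid 13 by cutting the C4–CH3 bond. Cutting C4–CH3 rather than C4–CH2OH is the point: an electrophile enters a C3 enolate at C4 anti to the axial C10 methyl, so the carbon that is added last ends equatorial. The methyl must therefore be added last and the ester carbon must already be in place. The precursor loses one quaternary centre and one stereocentre.

**C5–H, C9–H and the C12–O bond.** Acid 13 is traced to tricyclic enone butenolide 11. A dissolving-metal reduction is needed anyway to set the trans ring fusion at C5. The same electrons cleave the allylic C12–O bond of a butenolide and leave a dienolate whose α-protonation gives C9–H and the C8=C12 methylene. This replaces a separate methylenation of a C8 ketone next to a β-oxygenated, epimerizable C9. Compound 11 has one stereocentre where 13 has three fixed ones.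

**C9–C10 bond (key disconnection).** Enone 11 comes from cross-conjugated dienone 10 by saturation of C1=C2, and 10 from phenol 9 by cutting C9–C10. In the forward direction this is a palladium-catalysed enantioselective dearomative cyclization. Against the polyene cuts (C4–C5 and C9–C10 together), it separates the absolute-configuration problem, solved once at C10 by a ligand, from the relative one, solved afterwards by the C10 methyl. Phenol 9 is flat and achiral: two rings joined by an ethylene chain. The forward step must pick the para carbon C10 over the ortho carbon C4, pick carbon over oxygen, and pick one enantioface.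

**C7–C8 and C6–C7 bonds; the arene.** Phenol 9 comes from methyl ether 8. Compound 8 comes from alkylboronate 6 and commercial 3,4-dibromofuran-2(5H)-one 7 by coupling at the more reactive C4–Br; the C3–Br that remains is the handle for the key step. Boronate 6 comes from methyl 6-methoxy-2,3-dimethylbenzoate 3 and iodomethylboronate 4 by lateral lithiation (through lithium species 5). The ester on the future C4 therefore has three roles: it acidifies the ortho methyl for chain building, blocks and deactivates the ortho carbon in the key step, and becomes the axial hydroxymethyl. Arene 3 comes from 2,3-dimethylbenzoic acid 1 through salicylic acid 2 by carboxylate-directed C–H hydroxylation and methylation.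

## Roads not taken

**Alternative 1:** (the most obvious) cut C4–C5 and C9–C10 together, with a polyene bicyclization of the farnesyl ether of 16.
- Forward key step: epoxide-initiated cyclization of epoxy alcohol A1 (SeO2 oxidation of the terminal E-methyl, then asymmetric epoxidation), either with a Lewis acid or as a radical cyclization with Cp2TiCl (trivalent titanium).
- Why the chosen plan is better: allylic oxidation functionalizes the E-methyl, which a chair cyclization transmits into the equatorial C4 position, so the product is the C4 epimer A2. The radical variant erases the C4 configuration altogether.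
- The electron-poor, oxygenated epoxide terminus is a poor initiator. The allylic umbelliferyl ether is itself a leaving group under Lewis acids. Termination gives exo/endo alkene mixtures.
- The route is short but stereochemically mismatched at the hardest centre.

**Alternative 2:** cut C10–C1 and C4–C5 (Robinson annulation logic).
- Forward key step: an amine-catalysed asymmetric annulation of a 2-methyl-1,3-dione with a vinyl keto ester gives enedione ester A3 with C10 set.
- Ring A can then be finished as in steps 8–10 here, but ring B arrives as a bare C9 ketone. C11, C12, the C8 methylene and the C9 stereocentre would all have to be added one by one (homologation at C9, oxidation and methylenation at C8, control of C9 next to the new alkene).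
- That is a long linear tail on a hindered ketone flanked by the quaternary C10. The chosen plan brings C11 and C12 in one commercial four-carbon piece and unveils the C8/C9 array in a step that is needed anyway.

**Alternative 3:** the same C9–C10 cut with reversed polarity.
- Forward key step: oxidation of phenol A4 with PhI(OAc)2 (trivalent iodine) to a phenoxonium ion, trapped at C10 by a tethered allylsilane. This would give dienone A5 with the exocyclic methylene and the C9 centre in one step through a chair transition state.
- Why the chosen plan is better: the event has no reliable enantioselective version, because the nucleophile attacks a carbon remote from the iodine centre, so A5 would be racemic.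
- A4 needs a geometrically pure trisubstituted allylsilane (several extra steps), and an electron-poor salicylate has to be oxidized in the presence of an oxidizable allylsilane.
- The chosen plan gives up direct formation of C9 in exchange for catalyst control at C10, and recovers C9 without extra steps.

Key step: step 6

Assumption: the sense of induction of the P-chiral ligand with an alkenyl bromide cannot be predicted with certainty. The antipode that gives (9aR)-10 is identified in the first run and used thereafter. Compounds 4, 7 and 16 are taken as commercial.

## Steps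

Step 1
Reactants: 1 2,3-dimethylbenzoic acid
Product: 2 6-hydroxy-2,3-dimethylbenzoic acid
Conditions: Pd(OAc)2 (10 mol %), KOAc, 1,4-benzoquinone, O2 (1 atm), DMA, 115 °C
Reagents that add atoms: dioxygen, O=O
Why: Carboxylate-directed palladium-catalysed ortho C–H hydroxylation of a benzoic acid; C6 is the only free ortho position of 1 and is unhindered, and molecular oxygen supplies the oxygen atom.

Step 2
Reactants: 2 6-hydroxy-2,3-dimethylbenzoic acid
Product: 3 methyl 6-methoxy-2,3-dimethylbenzoate
Conditions: MeI (excess), K2CO3, DMF, 50 °C
Reagents that add atoms: iodomethane, CI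
Why: Double O-alkylation (ester formation and Williamson etherification); excess MeI/K2CO3 in DMF methylates both the carboxylate and the hydrogen-bonded salicylic phenol.

Step 3
Reactants: 3 methyl 6-methoxy-2,3-dimethylbenzoate; 4 2-(iodomethyl)-4,4,5,5-tetramethyl-1,3,2-dioxaborolane
Product: 6 methyl 6-methoxy-3-methyl-2-[2-(4,4,5,5-tetramethyl-1,3,2-dioxaborolan-2-yl)ethyl]benzoate, via benzylic lithium species 5 (not isolated)
Conditions: LiN(iPr)2 (1.05 equiv), THF, −78 °C; then 4, −78 to 23 °C
Reagents that add atoms: none
Why: Lateral lithiation of an ortho-toluate: only the methyl ortho to the ester is acidified (extended ester enolate), the other methyl is not. The anion adds to boron of 4 and the benzylic carbon migrates to CH2 with loss of iodide (Matteson-type homologation), giving the primary alkylboronate with C6–C7 formed.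

Step 4
Reactants: 6 methyl 6-methoxy-3-methyl-2-[2-(4,4,5,5-tetramethyl-1,3,2-dioxaborolan-2-yl)ethyl]benzoate; 7 3,4-dibromofuran-2(5H)-one
Product: 8 methyl 2-[2-(4-bromo-5-oxo-2,5-dihydrofuran-3-yl)ethyl]-6-methoxy-3-methylbenzoate
Conditions: PdCl2(dppf) (5 mol %), Ag2O (2.5 equiv), THF, 65 °C
Reagents that add atoms: none
Why: Site-selective B-alkyl Suzuki–Miyaura coupling: oxidative addition is much faster at C4–Br of 7 (β to the carbonyl, a vinylogous acyl bromide) than at C3–Br, so C7–C8 forms and the α-bromide is kept. Silver oxide activates the boronate without aqueous base, which would open the lactone.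

Step 5
Reactants: 8 methyl 2-[2-(4-bromo-5-oxo-2,5-dihydrofuran-3-yl)ethyl]-6-methoxy-3-methylbenzoate
Product: 9 methyl 2-[2-(4-bromo-5-oxo-2,5-dihydrofuran-3-yl)ethyl]-6-hydroxy-3-methylbenzoate
Conditions: BCl3, CH2Cl2, −78 to 0 °C; aqueous NaHCO3 work-up
Reagents that add atoms: none
Why: Chelation-assisted aryl methyl ether cleavage: BCl3 bound to the ester carbonyl removes only the ortho methoxy methyl; the methyl ester, alkenyl bromide and lactone are untouched.

Step 6
Reactants: 9 methyl 2-[2-(4-bromo-5-oxo-2,5-dihydrofuran-3-yl)ethyl]-6-hydroxy-3-methylbenzoate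
Product: 10 methyl (9aR)-9a-methyl-1,7-dioxo-1,3,4,5,7,9a-hexahydronaphtho[1,2-c]furan-6-carboxylate
Conditions: [Pd(C3H5)Cl]2 (2.5 mol %), P-chiral monophosphine AntPhos (3-tert-butyl-4-(9-anthryl)-2,3-dihydrobenzo[d][1,3]oxaphosphole, 6 mol %, antipode giving 9aR), K2CO3, toluene (0.02 M), 90 °C
Reagents that add atoms: none
Why: Zerovalent palladium inserts into the C9–Br bond of the α-bromobutenolide; carbonate forms the phenoxide, which replaces bromide on divalent palladium and slips from the O-bound to the C10-bound (para) cyclohexadienone form, and C–C reductive elimination then forges C9–C10 and returns zerovalent palladium. The closest known reaction type is the palladium-catalysed enantioselective dearomative cyclization of 3-[2-(2-bromoaryl)ethyl]-4-methylphenols to 4a-methylphenanthren-2-ones with P-chiral monophosphines, together with dearomatizing reductive eliminations from alkenylpalladium phenoxides; here the cyclic alkenyl bromide holds the tether cis to the C–Pd bond just as an ortho-substituted aryl bromide does. Ring B is closed as a six-membered ring by C(sp2)–C(sp3) reductive elimination from a seven-membered palladacycle (Pd, C9, C8, C7, C6, C5, C10). The quaternary C10 is the only new stereocentre and its configuration is fixed by the ligand, which selects the phenoxide face that binds palladium. Para over ortho attack is needed: both would give six-membered rings, but C4 carries the ester, which blocks it sterically and lowers its nucleophilicity, while the para carbon has the larger phenoxide coefficient. C- over O-alkenylation is secured because the two-carbon tether cannot reach the oxygen, and high dilution suppresses the intermolecular ether. Weak heterogeneous carbonate in toluene deprotonates the phenol but not the butenolide CH2.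

Step 7
Reactants: 10 methyl (9aR)-9a-methyl-1,7-dioxo-1,3,4,5,7,9a-hexahydronaphtho[1,2-c]furan-6-carboxylate
Product: 11 methyl (9aR)-9a-methyl-1,7-dioxo-1,3,4,5,7,8,9,9a-octahydronaphtho[1,2-c]furan-6-carboxylate
Conditions: H2 (1 atm), RhCl(PPh3)3 (5 mol %), benzene/EtOH, 23 °C
Reagents that add atoms: none
Why: Homogeneous hydrogenation with RhCl(PPh3)3 saturates only the cis-disubstituted C1=C2 bond; the two tetrasubstituted alkenes (C4=C5 and the butenolide C8=C9) are inert, as in the selective reduction of steroidal 1,4-dien-3-ones to 4-en-3-ones.

Step 8
Reactants: 11 methyl (9aR)-9a-methyl-1,7-dioxo-1,3,4,5,7,8,9,9a-octahydronaphtho[1,2-c]furan-6-carboxylate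
Product: 13 (1R,4aR,5RS,8aR)-5-(methoxycarbonyl)-8a-methyl-2-methylidene-6-oxodecahydronaphthalene-1-carboxylic acid, via trilithium enolate dienediolate 12 (not isolated)
Conditions: Li (6 equiv), NH3 (l)/THF, −78 °C; isoprene; solid NH4Cl, −78 to 23 °C; work-up at pH 3
Reagents that add atoms: none
Why: Dissolving-metal reduction doing two jobs: the doubly activated C4=C5 bond is reduced with axial protonation at C5 anti to the C10 methyl (trans-decalin, as for 10-methyl-4-en-3-ones) and parks as the β-keto ester enolate, while two further electrons cleave the allylic C12–O bond of the butenolide (vinylogous α-acyloxy carbonyl reduction) to a carboxylate dienolate. Kinetic α-protonation of that dienolate at C9 by NH4Cl, axially and from the face opposite the axial C10 methyl, gives the β,γ-unsaturated acid with C8=C12 exocyclic and C11 equatorial; because the dienolate is generated only toward C12, no ring-alkene isomer can form.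

Step 9
Reactants: 13 (1R,4aR,5RS,8aR)-5-(methoxycarbonyl)-8a-methyl-2-methylidene-6-oxodecahydronaphthalene-1-carboxylic acid
Product: 14 dimethyl (1R,4aS,5S,8aR)-5,8a-dimethyl-2-methylidene-6-oxodecahydronaphthalene-1,5-dicarboxylate
Conditions: MeI (excess), K2CO3, acetone, 23–40 °C
Reagents that add atoms: iodomethane, CI
Why: C-Alkylation of a β-keto ester enolate: the face of C4 syn to the axial C10 methyl is blocked (1,3-diaxial), so MeI enters anti and the methyl ends equatorial with the ester axial, cis to the C10 methyl (the long-known outcome for 4-alkoxycarbonyl-10-methyl-3-decalones). The carboxylate is esterified in the same pot, and the weak base does not deprotonate C9.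

Step 10
Reactants: 14 dimethyl (1R,4aS,5S,8aR)-5,8a-dimethyl-2-methylidene-6-oxodecahydronaphthalene-1,5-dicarboxylate
Product: 15 (1R,2R,4aR,5R,8aS)-1,5-bis(hydroxymethyl)-1,4a-dimethyl-6-methylidenedecahydronaphthalen-2-ol
Conditions: LiAlH4 (excess), THF, 0 °C to reflux; aqueous NaOH work-up
Reagents that add atoms: none
Why: Global hydride reduction: hydride attacks the C3 ketone axially, from the face opposite the axial C4 ester, to give the equatorial alcohol cis to the C4 carbon substituent (as for 4,4-disubstituted 3-ketones of this ring system). Both esters go to primary alcohols and the unconjugated exocyclic alkene is inert.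

Step 11
Reactants: 15 (1R,2R,4aR,5R,8aS)-1,5-bis(hydroxymethyl)-1,4a-dimethyl-6-methylidenedecahydronaphthalen-2-ol; 16 7-hydroxy-2H-chromen-2-one (umbelliferone)
Product: 17 7-{[(1R,4aS,5R,6R,8aR)-6-hydroxy-5-(hydroxymethyl)-5,8a-dimethyl-2-methylidenedecahydronaphthalen-1-yl]methoxy}-2H-chromen-2-one (CNP0149624.1)
Conditions: PPh3, DIAD (1.3 equiv each), THF, 0 to 23 °C
Reagents that add atoms: none
Why: Mitsunobu etherification with an acidic phenol (pKa about 8): the oxyphosphonium ion forms and is displaced only at the unhindered primary C11–OH, while the axial neopentyl CH2OH on C4 and the secondary C3–OH flanked by a quaternary carbon react far more slowly. The neutral conditions leave the coumarin lactone and the exocyclic alkene untouched, and no stereocentre is involved.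

## Compound list

1 | 2,3-dimethylbenzoic acid | Cc1cccc(C(=O)O)c1C | starting material
2 | 6-hydroxy-2,3-dimethylbenzoic acid | Cc1ccc(O)c(C(=O)O)c1C | intermediate
3 | methyl 6-methoxy-2,3-dimethylbenzoate | COC(=O)c1c(OC)ccc(C)c1C | intermediate
4 | 2-(iodomethyl)-4,4,5,5-tetramethyl-1,3,2-dioxaborolane | CC1(C)OB(CI)OC1(C)C | starting material
5 | [3-methoxy-2-(methoxycarbonyl)-6-methylphenyl]methyllithium | [Li]Cc1c(C)ccc(OC)c1C(=O)OC | intermediate (not isolated)
6 | methyl 6-methoxy-3-methyl-2-[2-(4,4,5,5-tetramethyl-1,3,2-dioxaborolan-2-yl)ethyl]benzoate | COC(=O)c1c(OC)ccc(C)c1CCB1OC(C)(C)C(C)(C)O1 | intermediate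
7 | 3,4-dibromofuran-2(5H)-one | O=C1OCC(Br)=C1Br | starting material
8 | methyl 2-[2-(4-bromo-5-oxo-2,5-dihydrofuran-3-yl)ethyl]-6-methoxy-3-methylbenzoate | COC(=O)c1c(OC)ccc(C)c1CCC1=C(Br)C(=O)OC1 | intermediate
9 | methyl 2-[2-(4-bromo-5-oxo-2,5-dihydrofuran-3-yl)ethyl]-6-hydroxy-3-methylbenzoate | COC(=O)c1c(O)ccc(C)c1CCC1=C(Br)C(=O)OC1 | intermediate
10 | methyl (9aR)-9a-methyl-1,7-dioxo-1,3,4,5,7,9a-hexahydronaphtho[1,2-c]furan-6-carboxylate | C[C@@]12C=CC(=O)C(C(=O)OC)=C1CCC1=C2C(=O)OC1 | intermediate
11 | methyl (9aR)-9a-methyl-1,7-dioxo-1,3,4,5,7,8,9,9a-octahydronaphtho[1,2-c]furan-6-carboxylate | C[C@@]12CCC(=O)C(C(=O)OC)=C1CCC1=C2C(=O)OC1 | intermediate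
12 | trilithium salt: lithium enolate of the ring A β-keto ester and dilithium dienediolate of the C11 carboxylate | C=C1CC[C@@H]2C(C(=O)OC)=C(O[Li])CC[C@@]2(C)C1=C(O[Li])O[Li] | intermediate (not isolated)
13 | (1R,4aR,5RS,8aR)-5-(methoxycarbonyl)-8a-methyl-2-methylidene-6-oxodecahydronaphthalene-1-carboxylic acid (C5 of this name epimerizes through the enol) | C=C1CC[C@@H]2C(C(=O)OC)C(=O)CC[C@@]2(C)[C@@H]1C(=O)O | intermediate
14 | dimethyl (1R,4aS,5S,8aR)-5,8a-dimethyl-2-methylidene-6-oxodecahydronaphthalene-1,5-dicarboxylate | C=C1CC[C@@H]2[C@](C)(C(=O)OC)C(=O)CC[C@@]2(C)[C@@H]1C(=O)OC | intermediate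
15 | (1R,2R,4aR,5R,8aS)-1,5-bis(hydroxymethyl)-1,4a-dimethyl-6-methylidenedecahydronaphthalen-2-ol | C=C1CC[C@@H]2[C@](C)(CO)[C@H](O)CC[C@@]2(C)[C@@H]1CO | intermediate
16 | 7-hydroxy-2H-chromen-2-one (umbelliferone) | O=c1ccc2ccc(O)cc2o1 | starting material
17 | 7-{[(1R,4aS,5R,6R,8aR)-6-hydroxy-5-(hydroxymethyl)-5,8a-dimethyl-2-methylidenedecahydronaphthalen-1-yl]methoxy}-2H-chromen-2-one | C=C1CC[C@@H]2[C@](C)(CO)[C@H](O)CC[C@@]2(C)[C@@H]1COc1ccc2ccc(=O)oc2c1 | target

## Step count and risk

Total: 11 steps. Longest linear sequence: 11 steps from 1 (4, 7 and 16 are purchased).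

**Step 6 (key step).**
- Most likely to go wrong: erosion of enantioselectivity, because the ligand pocket was shaped for arylpalladium phenoxides and here the palladium sits on an alkenyl carbon flanked by a lactone carbonyl. Protodebromination is the second concern.
- Fallback (from 9, rejoining at 13): cyclize with an achiral phosphine (Pd2(dba)3, P(tBu)3, K2CO3, toluene) to the racemic dienone F1. Carry it through steps 7 and 8 to the racemic enone butenolide F2 and the racemic acid F3. Resolve the acid by crystallization of its 1-phenylethylammonium salt F4 (using the amine enantiomer that pairs with the wanted acid), then acidify to return 13. The acid function appears in the route anyway, so no handle has to be added.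

**Step 8.**
- Most likely to go wrong: protonation of the dienediolate at the exocyclic terminus C12, or amide-mediated migration of the new double bond into conjugation before the quench, giving the 8,9-unsaturated acid. Simple saturation of the butenolide is less likely, since carboxylate is a good leaving group.
- Fallback (from 11, rejoining at 14): accept the conjugated keto ester acid F5 and methylate it as in step 9 to the conjugated keto diester F6. Then deconjugate photochemically (254 nm, hexane, catalytic 1,2-dimethylimidazole). The excited enoate takes a hydrogen only from the γ-carbon cis to the ester, which here is the C12 methyl and not C7, and the photodienol ketonizes at C9 from the open face to give 14. This replaces a protonation-controlled step by a geometry-controlled 1,5-hydrogen shift.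

**Step 4.**
- Most likely to go wrong: slow transmetalation of the primary alkyl pinacol boronate, so that reduction or homocoupling of 7 takes over.
- Fallback (from 3, rejoining at 8): lithiate as in step 3 and alkylate with chloroiodomethane to the chloride F7. Exchange with NaI in acetone to the iodide F8. Insert zinc (Zn dust, LiCl, THF) to the alkylzinc iodide F9, and run a Negishi coupling with 7 (Pd(PPh3)4, THF, 23 °C) at the same C4–Br to give 8.

**Step 11.**
- Most likely to go wrong: consumption of the Mitsunobu betaine by the 1,3-diol (cyclic phosphorane) together with sluggish substitution at the β-branched C11, giving low conversion or mixed ethers.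
- Fallback (from 15, rejoining at 17): protect the C3 hydroxyl and the C4 hydroxymethyl as the acetonide F10 (2,2-dimethoxypropane, PPTS). Convert C11–OH to the mesylate F11 (MsCl, Et3N). Displace with 16 and Cs2CO3 in DMF at 60 °C to the ether acetonide F12, and remove the acetonide with PPTS in aqueous methanol to give 17.

**Step 1.**
- Most likely to go wrong: incomplete C–H palladation, or over-oxidation of the electron-rich product under the aerobic conditions.
- Fallback (bypasses 1 and 2, rejoining at 3): build the arene instead of oxidizing it. Condense methyl acetoacetate F13 with tiglic aldehyde F14 (catalytic NaOMe in MeOH, then HCl; Michael addition followed by aldol condensation) to the cyclohexenone ester F15. Aromatize with CuBr2/LiBr in refluxing MeCN to methyl 6-hydroxy-2,3-dimethylbenzoate F16, and O-methylate (MeI, K2CO3) to 3.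

## Further compounds

F1 | step 6 | racemic methyl 9a-methyl-1,7-dioxo-1,3,4,5,7,9a-hexahydronaphtho[1,2-c]furan-6-carboxylate | CC12C=CC(=O)C(C(=O)OC)=C1CCC1=C2C(=O)OC1
F2 | step 6 | racemic methyl 9a-methyl-1,7-dioxo-1,3,4,5,7,8,9,9a-octahydronaphtho[1,2-c]furan-6-carboxylate | CC12CCC(=O)C(C(=O)OC)=C1CCC1=C2C(=O)OC1
F3 | step 6 | racemic 5-(methoxycarbonyl)-8a-methyl-2-methylidene-6-oxodecahydronaphthalene-1-carboxylic acid (relative configuration as in 13) | C=C1CCC2C(C(=O)OC)C(=O)CCC2(C)C1C(=O)O
F4 | step 6 | 1-phenylethylammonium salt of acid 13 (the SMILES omits the stereocentre of the enantiopure amine) | C=C1CC[C@@H]2C(C(=O)OC)C(=O)CC[C@@]2(C)[C@@H]1C(=O)[O-].CC([NH3+])c1ccccc1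
F5 | step 8 | (4aR,8aR)-5-(methoxycarbonyl)-2,8a-dimethyl-6-oxo-3,4,4a,5,6,7,8,8a-octahydronaphthalene-1-carboxylic acid (conjugated isomer of 13) | CC1=C(C(=O)O)[C@]2(C)CCC(=O)C(C(=O)OC)[C@H]2CC1
F6 | step 8 | dimethyl (4aS,5S,8aR)-2,5,8a-trimethyl-6-oxo-3,4,4a,5,6,7,8,8a-octahydronaphthalene-1,5-dicarboxylate (conjugated isomer of 14) | CC1=C(C(=O)OC)[C@]2(C)CCC(=O)[C@@](C)(C(=O)OC)[C@H]2CC1
F7 | step 4 | methyl 2-(2-chloroethyl)-6-methoxy-3-methylbenzoate | COC(=O)c1c(OC)ccc(C)c1CCCl
F8 | step 4 | methyl 2-(2-iodoethyl)-6-methoxy-3-methylbenzoate | COC(=O)c1c(OC)ccc(C)c1CCI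
F9 | step 4 | {2-[3-methoxy-2-(methoxycarbonyl)-6-methylphenyl]ethyl}zinc iodide | COC(=O)c1c(OC)ccc(C)c1CC[Zn]I
F10 | step 11 | acetonide of 15 (1,3-dioxane across the C3 hydroxyl and the C4 hydroxymethyl; C11 alcohol free) | C=C1CC[C@@H]2[C@]3(C)COC(C)(C)O[C@@H]3CC[C@@]2(C)[C@@H]1CO
F11 | step 11 | C11 methanesulfonate of the acetonide of 15 | C=C1CC[C@@H]2[C@]3(C)COC(C)(C)O[C@@H]3CC[C@@]2(C)[C@@H]1COS(C)(=O)=O
F12 | step 11 | acetonide of 17 | C=C1CC[C@@H]2[C@]3(C)COC(C)(C)O[C@@H]3CC[C@@]2(C)[C@@H]1COc1ccc2ccc(=O)oc2c1
F13 | step 1 | methyl acetoacetate | CC(=O)CC(=O)OC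
F14 | step 1 | (E)-2-methylbut-2-enal (tiglic aldehyde) | C/C=C(\C)C=O
F15 | step 1 | methyl 5,6-dimethyl-2-oxocyclohex-3-ene-1-carboxylate (racemic diastereomer mixture) | COC(=O)C1C(C)C(C)C=CC1=O
F16 | step 1 | methyl 6-hydroxy-2,3-dimethylbenzoate | COC(=O)c1c(O)ccc(C)c1C
A1 | alternative 1 | 7-({(2E,6E)-9-[(2R,3R)-3-(hydroxymethyl)-3-methyloxiran-2-yl]-3,7-dimethylnona-2,6-dien-1-yl}oxy)-2H-chromen-2-one | O=c1ccc2ccc(OC/C=C(\C)CC/C=C(\C)CC[C@H]3O[C@]3(C)CO)cc2o1
A2 | alternative 1 | 7-{[(1R,4aS,5S,6R,8aR)-6-hydroxy-5-(hydroxymethyl)-5,8a-dimethyl-2-methylidenedecahydronaphthalen-1-yl]methoxy}-2H-chromen-2-one (C4 epimer of 17 in drimane locants) | C=C1CC[C@@H]2[C@@](C)(CO)[C@H](O)CC[C@@]2(C)[C@@H]1COc1ccc2ccc(=O)oc2c1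
A3 | alternative 2 | methyl (4aR)-4a-methyl-2,5-dioxo-2,3,4,4a,5,6,7,8-octahydronaphthalene-1-carboxylate | COC(=O)C1=C2CCCC(=O)[C@]2(C)CCC1=O
A4 | alternative 3 | methyl 2-[(3Z)-5-{[tert-butyl(dimethyl)silyl]oxy}-3-[(trimethylsilyl)methyl]pent-3-en-1-yl]-6-hydroxy-3-methylbenzoate | COC(=O)c1c(O)ccc(C)c1CC/C(C[Si](C)(C)C)=C/CO[Si](C)(C)C(C)(C)C
A5 | alternative 3 | racemic methyl 5-({[tert-butyl(dimethyl)silyl]oxy}methyl)-4a-methyl-6-methylidene-2-oxo-2,4a,5,6,7,8-hexahydronaphthalene-1-carboxylate | C=C1CCC2=C(C(=O)OC)C(=O)C=CC2(C)C1CO[Si](C)(C)C(C)(C)C
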